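The route rests on cutting the side chain between benzylic C1″ and vinylic C2″. One operation, a Petasis-type three-component condensation, joins commercial (2R,3R)-taxifolin (as its 3,7,3′,4′-tetra-TBS ether), formaldehyde and an (E)-alkenylboronic acid that already carries the (R)-C6″ oxygen: boron binds O5, delivers CH2O to C6, and the resulting dioxaborin opens to an A-ring ortho-quinone methide (C5=O, C6=CH2) that takes the alkenyl group from boron. The step exploits the O5–H/C6–H pair of ring A: O5 is the only free phenol and C6 its only open ortho carbon, so C6 versus C8 is settled by the boron tether. The boronic acid stems from a CBS reduction and a Negishi carboalumination.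

Key step: step 8

Remark: (2R,3R)-taxifolin (dihydroquercetin) is assumed to be bought as the enantiopure bulk natural product, so C2 and C3 are taken from it unchanged; side-chain carbons are numbered C1″ (benzylic CH2) to C8″.

**Step 1**
Reactants: 1 pent-4-ynoic acid
Product: 2 N-methoxy-N-methylpent-4-ynamide
Conditions: CDI, CH2Cl2, rt; then MeNH(OMe)·HCl, rt
Reagents that add atoms: N,O-dimethylhydroxylamine hydrochloride, CNOC.Cl
Why: Weinreb amide formation through the acyl imidazole; the terminal alkyne is inert and no stereocentre is involved.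

**Step 2**
Reactants: 2 N-methoxy-N-methylpent-4-ynamide
Product: 3 2-methylhept-1-en-6-yn-3-one
Conditions: isopropenylMgBr (2.3 equiv), THF, −20 → 0 °C; inverse quench into cold 1 M HCl
Reagents that add atoms: isopropenylmagnesium bromide, C=C(C)[Mg]Br
Why: Weinreb ketone synthesis: the first equivalent only deprotonates the alkyne C–H, and the second adds once because the chelated tetrahedral adduct survives until the acidic quench, which also protonates the released amine before it can add to the enone.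

**Step 3**
Reactants: 3 2-methylhept-1-en-6-yn-3-one
Product: 4 (3R)-2-methylhept-1-en-6-yn-3-ol
Conditions: (S)-Me-CBS (20 mol %), catecholborane (1.5 equiv), PhMe, −78 °C; MeOH, then aq. NaOH wash
Reagents that add atoms: none
Why: CBS reduction: the ketone should bind the catalyst boron anti to the bulkier α-branched isopropenyl group, so hydride goes to the face that gives the (R)-carbinol (the sense in which the (S)-catalyst gives (R)-1-phenylethanol), while catecholborane at −78 °C should neither hydroborate the alkyne nor reduce the enone in the 1,4-sense.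

**Step 4**
Reactants: 4 (3R)-2-methylhept-1-en-6-yn-3-ol
Product: 5 (3R)-3-(tert-butyldimethylsilyloxy)-2-methylhept-1-en-6-yne
Conditions: TBSCl, imidazole, DMF, rt
Reagents that add atoms: tert-butyldimethylsilyl chloride, CC(C)(C)[Si](C)(C)Cl
Why: Standard silyl ether formation on the secondary allylic alcohol; the C–O bond is not broken, so the (R) centre is retained.

**Step 5**
Reactants: 5 (3R)-3-(tert-butyldimethylsilyloxy)-2-methylhept-1-en-6-yne
Product: 7 (3R,6E)-3-(tert-butyldimethylsilyloxy)-7-iodo-2,6-dimethylhepta-1,6-diene, via alkenylalane 6 (not isolated)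
Conditions: AlMe3 (2.5 equiv), Cp2ZrCl2 (0.25 equiv), CH2Cl2, 0 °C → rt; then I2, THF, −30 → 0 °C
Reagents that add atoms: trimethylaluminium, C[Al](C)C; iodine, II
Why: Negishi Zr-catalysed carboalumination adds Me–Al syn across the terminal alkyne with Al on the terminal carbon, and iodinolysis with retention then fixes the (E)-trisubstituted alkene; the 1,1-disubstituted alkene and the silyl ether should not react.

**Step 6**
Reactants: 7 (3R,6E)-3-(tert-butyldimethylsilyloxy)-7-iodo-2,6-dimethylhepta-1,6-diene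
Product: 10 [(1E,5R)-5-(tert-butyldimethylsilyloxy)-2,6-dimethylhepta-1,6-dien-1-yl]boronic acid, via alkenyllithium 8 (not isolated), via lithium triisopropoxyborate 9 (not isolated)
Conditions: t-BuLi (2.1 equiv), Et2O, −78 °C; B(OiPr)3, −78 °C → rt; cold 1 M HCl work-up
Reagents that add atoms: triisopropyl borate, CC(C)OB(OC(C)C)OC(C)C; water, O
Why: Iodine–lithium exchange with retention of alkene geometry, borylation of the alkenyllithium and hydrolysis of the ate complex (standard boronic acid synthesis).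

**Step 7**
Reactants: 11 (2R,3R)-taxifolin
Product: 12 (2R,3R)-3,7-bis(tert-butyldimethylsilyloxy)-2-[3,4-bis(tert-butyldimethylsilyloxy)phenyl]-5-hydroxychroman-4-one
Conditions: TBSCl (5 equiv), imidazole (8 equiv), DMF, 0 °C → rt
Reagents that add atoms: tert-butyldimethylsilyl chloride, CC(C)(C)[Si](C)(C)Cl
Why: Silyl ether formation on the three free phenols and the secondary 3-OH, whereas the 5-OH, hydrogen-bonded to the C4 carbonyl, should remain free; C2 and C3 are not touched under the mild base at low temperature.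

**Step 8**
Reactants: 12 (2R,3R)-3,7-bis(tert-butyldimethylsilyloxy)-2-[3,4-bis(tert-butyldimethylsilyloxy)phenyl]-5-hydroxychroman-4-one; 10 [(1E,5R)-5-(tert-butyldimethylsilyloxy)-2,6-dimethylhepta-1,6-dien-1-yl]boronic acid
Product: 16 (2R,3R)-3,7-bis(tert-butyldimethylsilyloxy)-2-[3,4-bis(tert-butyldimethylsilyloxy)phenyl]-6-[(2E,6R)-6-(tert-butyldimethylsilyloxy)-3,7-dimethylocta-2,7-dien-1-yl]-5-hydroxychroman-4-one, via dioxaborin 13 (not isolated), via quinone-methide boronate 14 (not isolated), via O5-borate 15 (not isolated)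
Conditions: 10 (1.5 equiv), (CH2O)n (3 equiv), (±)-3,3′-Br2-BINOL (20 mol %), EtCO2H (20 mol %), PhMe, 80 °C; pH 7 buffer work-up
Reagents that add atoms: formaldehyde (as paraformaldehyde), C=O
Why: Boronic acid 10 esterifies O5–H, the boron-bound formaldehyde is delivered to the single open ortho carbon C6 and condensation closes dioxaborin 13; acid/biphenol-assisted heterolysis of its CH2–O bond gives the A-ring ortho-quinone methide held on boron as ate complex 14 (C5=O→B, C6=CH2), and 1,4-migration of the alkenyl group from boron to the exocyclic CH2 through a six-membered transition state forms the C1″–C2″ bond and re-aromatises ring A to borate 15, which is hydrolysed on work-up. The closest known reactions are the biphenol-catalysed three-component condensation of phenols, aldehydes and alkenylboronates (Petasis-type, through ortho-quinone methides) and the boronic-acid-templated ortho-hydroxymethylation of phenols with paraformaldehyde. The only ring closed is the temporary six-membered 1,3,2-dioxaborin (C6–CH2 bond by boron-templated electrophilic aromatic substitution, then B–O condensation), which is reopened in the same flask; no ring of 16 is formed here. No stereocentre is created: the alkenyl group should migrate with retention of its (E) geometry, and C2, C3 and C6″ are untouched under these weakly acidic conditions. The step needs C6 over C8 and C-alkenylation at CH2 over attack at C4=O: C8 is para to O5 and flanked by silylated O7 and ring O1, so the O5-bound boron cannot reach it, and alkenylboronates do not add to ketones.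

**Step 9**
Reactants: 16 (2R,3R)-3,7-bis(tert-butyldimethylsilyloxy)-2-[3,4-bis(tert-butyldimethylsilyloxy)phenyl]-6-[(2E,6R)-6-(tert-butyldimethylsilyloxy)-3,7-dimethylocta-2,7-dien-1-yl]-5-hydroxychroman-4-one
Product: 17 (2R,3R)-2-(3,4-dihydroxyphenyl)-3,5,7-trihydroxy-6-[(2E,6R)-6-hydroxy-3,7-dimethylocta-2,7-dien-1-yl]chroman-4-one (CNP0280079.1)
Conditions: HF·pyridine, pyridine, THF, 0 °C → rt
Reagents that add atoms: none
Why: Fluoride-driven global desilylation cleaves all five Si–O bonds under buffered, weakly acidic conditions that should leave the base-sensitive flavanonol stereocentres, the allylic alcohol and the ortho-allyl phenol (no chroman closure) intact.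

**Compound list**
1 | pent-4-ynoic acid | C#CCCC(=O)O | starting material
2 | N-methoxy-N-methylpent-4-ynamide | C#CCCC(=O)N(C)OC | intermediate
3 | 2-methylhept-1-en-6-yn-3-one | C=C(C)C(=O)CCC#C | intermediate
4 | (3R)-2-methylhept-1-en-6-yn-3-ol | C=C(C)[C@H](O)CCC#C | intermediate
5 | (3R)-3-(tert-butyldimethylsilyloxy)-2-methylhept-1-en-6-yne | C=C(C)[C@H](O[Si](C)(C)C(C)(C)C)CCC#C | intermediate
6 | [(1E,5R)-5-(tert-butyldimethylsilyloxy)-2,6-dimethylhepta-1,6-dien-1-yl]dimethylalane | C=C(C)[C@H](O[Si](C)(C)C(C)(C)C)CC/C(C)=C/[Al](C)C | intermediate (not isolated)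
7 | (3R,6E)-3-(tert-butyldimethylsilyloxy)-7-iodo-2,6-dimethylhepta-1,6-diene | C=C(C)[C@H](O[Si](C)(C)C(C)(C)C)CC/C(C)=C/I | intermediate
8 | [(1E,5R)-5-(tert-butyldimethylsilyloxy)-2,6-dimethylhepta-1,6-dien-1-yl]lithium | C=C(C)[C@H](O[Si](C)(C)C(C)(C)C)CC/C(C)=C/[Li] | intermediate (not isolated)
9 | lithium [(1E,5R)-5-(tert-butyldimethylsilyloxy)-2,6-dimethylhepta-1,6-dien-1-yl]tri(propan-2-yloxy)borate | C=C(C)[C@H](O[Si](C)(C)C(C)(C)C)CC/C(C)=C/[B-](OC(C)C)(OC(C)C)OC(C)C.[Li+] | intermediate (not isolated)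
10 | [(1E,5R)-5-(tert-butyldimethylsilyloxy)-2,6-dimethylhepta-1,6-dien-1-yl]boronic acid | C=C(C)[C@H](O[Si](C)(C)C(C)(C)C)CC/C(C)=C/B(O)O | intermediate
11 | (2R,3R)-taxifolin, (2R,3R)-2-(3,4-dihydroxyphenyl)-3,5,7-trihydroxychroman-4-one | Oc1cc(O)cc2c1C(=O)[C@H](O)[C@@H](c1ccc(O)c(O)c1)O2 | starting material
12 | 3,7,3′,4′-tetra-O-TBS-(2R,3R)-taxifolin with free 5-OH | Oc1cc(O[Si](C)(C)C(C)(C)C)cc2c1C(=O)[C@H](O[Si](C)(C)C(C)(C)C)[C@@H](c1ccc(O[Si](C)(C)C(C)(C)C)c(O[Si](C)(C)C(C)(C)C)c1)O2 | intermediate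
13 | 4H-1,3,2-dioxaborin fused to ring A of 12 (ring O5–B–O–CH2–C6–C5), boron carrying the (1E,5R)-alkenyl group of 10 | C=C(C)[C@H](O[Si](C)(C)C(C)(C)C)CC/C(C)=C/B1OCc2c(O[Si](C)(C)C(C)(C)C)cc3c(c2O1)C(=O)[C@H](O[Si](C)(C)C(C)(C)C)[C@@H](c2ccc(O[Si](C)(C)C(C)(C)C)c(O[Si](C)(C)C(C)(C)C)c2)O3 | intermediate (not isolated)
14 | A-ring ortho-quinone methide of 12 (C5=O, C6=CH2, C7=C8, C8a=C4a) with the C5 oxygen bound to the alkenyl(dihydroxy)borate (ate complex) | C=C(C)[C@H](O[Si](C)(C)C(C)(C)C)CC/C(C)=C/[B-](O)(O)[O+]=C1C(=C)C(O[Si](C)(C)C(C)(C)C)=CC2=C1C(=O)[C@H](O[Si](C)(C)C(C)(C)C)[C@@H](c1ccc(O[Si](C)(C)C(C)(C)C)c(O[Si](C)(C)C(C)(C)C)c1)O2 | intermediate (not isolated)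
15 | 5-O-B(OH)2 borate ester of 16 | C=C(C)[C@H](O[Si](C)(C)C(C)(C)C)CC/C(C)=C/Cc1c(O[Si](C)(C)C(C)(C)C)cc2c(c1OB(O)O)C(=O)[C@H](O[Si](C)(C)C(C)(C)C)[C@@H](c1ccc(O[Si](C)(C)C(C)(C)C)c(O[Si](C)(C)C(C)(C)C)c1)O2 | intermediate (not isolated)
16 | 3,7,3′,4′,6″-penta-O-TBS ether of the target (free 5-OH; (2R,3R), side chain (2E,6R)) | C=C(C)[C@H](O[Si](C)(C)C(C)(C)C)CC/C(C)=C/Cc1c(O[Si](C)(C)C(C)(C)C)cc2c(c1O)C(=O)[C@H](O[Si](C)(C)C(C)(C)C)[C@@H](c1ccc(O[Si](C)(C)C(C)(C)C)c(O[Si](C)(C)C(C)(C)C)c1)O2 | intermediate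
17 | (2R,3R)-2-(3,4-dihydroxyphenyl)-3,5,7-trihydroxy-6-[(2E,6R)-6-hydroxy-3,7-dimethylocta-2,7-dien-1-yl]chroman-4-one | C=C(C)[C@H](O)CC/C(C)=C/Cc1c(O)cc2c(c1O)C(=O)[C@H](O)[C@@H](c1ccc(O)c(O)c1)O2 | target

**Step count**
Total: 9 steps. Longest linear sequence: 8 steps (steps 1–6, 8, 9); step 7 is a one-step branch.

**Steps most likely to fail**

1. Step 8. What may go wrong: slow or incomplete hydroxymethylation of the chelated, acyl-deactivated A ring; oligomerisation of the ortho-quinone methide or its cycloaddition with the isopropenyl group; protodeboronation of 10 before the alkenyl transfer. Fallback (Pd-catalysed benzylic Suzuki–Miyaura coupling, same bond): from 12, phenylboronic acid, paraformaldehyde and cat. EtCO2H in refluxing toluene should give the isolable 2-phenyl-dioxaborin F1. Exchange with propane-1,3-diol would free the 6-hydroxymethyl phenol F2, and Ac2O/pyridine/DMAP would give the diacetate F3. Coupling of its benzylic acetate with 10 ([Pd(allyl)Cl]2, 1,5-bis(diphenylphosphino)pentane, K2CO3, t-AmOH, 80 °C) should give the 5-O-acetyl coupled product F4. NH4OAc in aqueous MeOH would then remove the aryl acetate and return to 16.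

2. Step 3. What may go wrong: insufficient facial discrimination between the isopropenyl group and the but-3-ynyl chain in the CBS transition state, with some 1,4-reduction, leaving 4 of inadequate enantiopurity that would later appear as the C6″ epimer. Fallback (resolution instead of asymmetric reduction): from 3, Luche reduction (NaBH4, CeCl3·7H2O, MeOH, 0 °C) would give the racemic alcohol F5. Sharpless kinetic resolution (Ti(OiPr)4, L-(+)-DIPT, TBHP, 4 Å MS, CH2Cl2, −20 °C) should epoxidise the (S)-enantiomer to the erythro epoxy alcohol F6 and leave the (R)-alcohol, rejoining the route at 4.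

3. Step 7. What may go wrong: incomplete silylation of the hindered 3-OH or partial silylation of O5, giving mixtures; base-induced C2 epimerisation through B-ring quinone-methide ring opening before O4′ is capped. Fallback (exhaustive protection, then selective unmasking): from 11, TBSOTf/2,6-lutidine in CH2Cl2 at −78 → 0 °C would give the penta-silyl ether F7. Its 5-O-silyl group, peri to the C4 carbonyl, is the most labile and should be cleaved selectively with AcOH/THF/H2O at rt, returning to 12.

**Further compounds**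
F1 | step 8 | 2-phenyl-4H-1,3,2-dioxaborin fused to ring A of 12 (O5–B(Ph)–O–CH2–C6) | c1ccccc1B1OCc2c(O[Si](C)(C)C(C)(C)C)cc3c(c2O1)C(=O)[C@H](O[Si](C)(C)C(C)(C)C)[C@@H](c2ccc(O[Si](C)(C)C(C)(C)C)c(O[Si](C)(C)C(C)(C)C)c2)O3
F2 | step 8 | 6-(hydroxymethyl) derivative of 12 | OCc1c(O[Si](C)(C)C(C)(C)C)cc2c(c1O)C(=O)[C@H](O[Si](C)(C)C(C)(C)C)[C@@H](c1ccc(O[Si](C)(C)C(C)(C)C)c(O[Si](C)(C)C(C)(C)C)c1)O2
F3 | step 8 | 5-O-acetyl-6-(acetoxymethyl) derivative of 12 | CC(=O)OCc1c(O[Si](C)(C)C(C)(C)C)cc2c(c1OC(C)=O)C(=O)[C@H](O[Si](C)(C)C(C)(C)C)[C@@H](c1ccc(O[Si](C)(C)C(C)(C)C)c(O[Si](C)(C)C(C)(C)C)c1)O2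
F4 | step 8 | 5-O-acetate of 16 | C=C(C)[C@H](O[Si](C)(C)C(C)(C)C)CC/C(C)=C/Cc1c(O[Si](C)(C)C(C)(C)C)cc2c(c1OC(C)=O)C(=O)[C@H](O[Si](C)(C)C(C)(C)C)[C@@H](c1ccc(O[Si](C)(C)C(C)(C)C)c(O[Si](C)(C)C(C)(C)C)c1)O2
F5 | step 3 | racemic 2-methylhept-1-en-6-yn-3-ol | C=C(C)C(O)CCC#C
F6 | step 3 | (1S)-1-[(2R)-2-methyloxiran-2-yl]pent-4-yn-1-ol | C[C@@]1(CO1)[C@@H](O)CCC#C
F7 | step 7 | 3,5,7,3′,4′-penta-O-TBS-(2R,3R)-taxifolin | CC(C)(C)[Si](C)(C)Oc1cc(O[Si](C)(C)C(C)(C)C)cc2c1C(=O)[C@H](O[Si](C)(C)C(C)(C)C)[C@@H](c1ccc(O[Si](C)(C)C(C)(C)C)c(O[Si](C)(C)C(C)(C)C)c1)O2
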